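The time of reading is the open decision: the next flask gets 0.20 M of Z, and you can stop it at 8.0 h or leave it until 3.0 d.

| flask | Z | remark | time |
|---|---|---|---|
| autumn | 0.28 M | run made earlier |  |
| winter | 0.44 M | run made earlier |  |
| flask | 0.20 M |  | 3.0 d |

| run | time / h | J / % | E / % | Z / % |
|---|---|---|---|---|
| autumn | 6.00 | 0 | 14.2 | 64.0 |
| autumn | 12.0 | 0.1 | 23.1 | 45.6 |
| autumn | 20.0 | 0 | 31.9 | 33.1 |
| autumn | 25.0 | 0.5 | 32.1 | 28.4 |
| autumn | 30.0 | 0.1 | 31.5 | 25.0 |
| autumn | 40.0 | 2.1 | 34.9 | 19.9 |
| winter | 2.50 | 0.7 | 8.3 | 76.2 |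
| winter | 6.00 | 0 | 14.4 | 55.5 |
| winter | 12.0 | 1.1 | 22.3 | 37.4 |
| winter | 20.0 | 2.0 | 26.9 | 26.7 |
| winter | 25.0 | 0.9 | 27.2 | 21.7 |
| winter | 30.0 | 0 | 27.6 | 19.9 |
| winter | 40.0 | 2.9 | 27.2 | 15.7 |

(scatter of a reading: 1 percentage point)

- share of J in J plus E at 50 min
- share of J in J plus E at 8.0 h
- share of J in J plus E at 3.0 d



Write the balance of Z, the one charge. At 40.0 h the autumn run leaves 43.1% of its Z unaccounted for, and the stronger winter charge leaves more, 54.2%. So of these two runs, the stronger charge has the larger unseen loss.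

Yet the last readings of E over Z barely differ: 1.75 in autumn, 1.73 in winter. Pooled, this gives the standing ratio s, the E held per Z once E has stopped climbing, read as 1.74. It looks like thermodynamic rather than kinetic control of E.

J tells less. Through 30.0 h the autumn J stays at or below 0.5%, under the scatter of 1 percentage point, so an early share is barely readable. My decision is to hold the flask to 3.0 d. I expect E there to stand near s times Z. This reckoning gives a ratio, not a share.

The forecast gives 0.8%, 1.7% and 6% at the three times, with this ground: “This suggests J forms slowly, perhaps from E, with some concentration dependence”.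

The flask gives 1.92%, 2.09% and 4.49%, and each forecast value lies within its margin.

    Z ⇌ E (K = 1.60, k = 9.80 × 10⁻⁶ s⁻¹)
    Z ⇌ J (K = 71.0, k = 1.90 × 10⁻⁷ s⁻¹)
    2 Z → G (k = 2.80 × 10⁻⁵ M⁻¹ s⁻¹)

By their own step alone, both ways together, Z and E relax with a half-life of 0.504 d, short against 3.0 d and shorter than the 41.6 d of Z and J by their step, which is long against that time. At 3.0 d the flask holds E over Z at 1.81, beside the s of 1.74, with J at 1.67%, while the neighbour charged with 0.080 M holds 1.69, with J at 2.09% and a share of 4.33%.

The readings come from a simulation for substances that don't exist; the scatter is artificial.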